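**Plan**

- Enabling feature: ring B is a cyclohexa-2,5-dienone whose only sp3 atom, the methyl-bearing quaternary C5, lies para to the C8 oxygen. Ring B is therefore a para-cresol in disguise and C4–C5 is a phenolate para-alkylation bond (eremophilane numbering; β = face of the C5 methyl).
- Retrosynthetic cuts, in order: the O1–angeloyl ester bond, C9–H (back to a C9 bromide that blocks the ortho carbon), C4–C5 of ring A, the C7–C11 aryl–alkyl bond, and C1–C2.
- Forward: benzyl-protected 5-hydroxy-2-methylbenzaldehyde (ring B plus C1) is joined to a Grignard reagent from (R)-butane-1,3-diol (C2–C4 and C15). C7 is iodinated and coupled with a 2-chloropropanoate.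
- The phenol is then freed and brominated at C9, and the C4 mesylate closes ring A while ring B is dearomatised. Debromination, desilylation and angeloylation finish the route.
- Stereochemistry: C4 from the diol (4R carbinol, inverted to 4S in the ring closure); C1 from a CBS reduction (1R); C11 from a ligand-controlled nickel coupling (11S); C5 from the chair-like ring closure steered by C1 and C4 (5S).
- C12 travels as a benzyl ester and enters the ring closure as a free carboxylate, so that C11 cannot epimerise under base; it is methylated in the same flask.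

Key step: step 15

Assumption: the SMILES is read as (1R,4S,5S,11S) with the angelate, the C4 methyl and the C5 methyl all β, and racemic benzyl 2-chloropropanoate is taken as purchasable (otherwise one step from 2-chloropropanoyl chloride and benzyl alcohol).

**Route**

Step 1
Reactants: 1 (R)-butane-1,3-diol
Product: 2 (R)-3-hydroxybutyl 4-methylbenzenesulfonate
Conditions: TsCl (1.0 equiv), Et3N, CH2Cl2, −20 → 0 °C
Reagents that add atoms: 4-toluenesulfonyl chloride, Cc1ccc(cc1)S(Cl)(=O)=O
Why: Selective sulfonylation of the primary hydroxyl of a 1,3-diol, which reacts faster than the secondary one at low temperature and leaves the carbinol stereocentre untouched.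

Step 2
Reactants: 2 (R)-3-hydroxybutyl 4-methylbenzenesulfonate
Product: 3 (R)-3-(tert-butyldimethylsilyloxy)butyl 4-methylbenzenesulfonate
Conditions: TBSCl, imidazole, DMF, 23 °C
Reagents that add atoms: tert-butyldimethylsilyl chloride, CC(C)(C)[Si](C)(C)Cl
Why: Standard silylation of a secondary alcohol with a silyl chloride and imidazole, to which the primary tosylate is inert.

Step 3
Reactants: 3 (R)-3-(tert-butyldimethylsilyloxy)butyl 4-methylbenzenesulfonate
Product: 4 (R)-(4-bromobutan-2-yl)oxy(tert-butyl)dimethylsilane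
Conditions: LiBr, acetone, reflux
Reagents that add atoms: lithium bromide, [Li+].[Br-]
Why: Finkelstein-type SN2 displacement of the primary tosylate by bromide, remote from the stereocentre.

Step 4
Reactants: 5 5-hydroxy-2-methylbenzaldehyde
Product: 6 5-(benzyloxy)-2-methylbenzaldehyde
Conditions: BnBr, K2CO3, DMF, 23 °C
Reagents that add atoms: benzyl bromide, BrCc1ccccc1
Why: Williamson etherification of the phenol, giving an ether that survives organometallic, hydride and nickel chemistry and is later removed by hydrogenolysis.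

Step 5
Reactants: 4 (R)-(4-bromobutan-2-yl)oxy(tert-butyl)dimethylsilane; 6 5-(benzyloxy)-2-methylbenzaldehyde
Product: 8 (4R)-1-[5-(benzyloxy)-2-methylphenyl]-4-(tert-butyldimethylsilyloxy)pentan-1-ol (both C1 epimers), via Grignard reagent 7 (not isolated)
Conditions: Mg turnings, I2 (cat.), THF, 40 °C; then 6, THF, −20 → 0 °C
Reagents that add atoms: none
Why: Grignard addition of a γ-silyloxyalkylmagnesium bromide to the aryl aldehyde forms C1–C2, and the C1 epimer mixture does not matter because C1 is oxidised in the next step.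

Step 6
Reactants: 8 (4R)-1-[5-(benzyloxy)-2-methylphenyl]-4-(tert-butyldimethylsilyloxy)pentan-1-ol
Product: 9 (R)-1-[5-(benzyloxy)-2-methylphenyl]-4-(tert-butyldimethylsilyloxy)pentan-1-one
Conditions: Dess–Martin periodinane, CH2Cl2, 23 °C
Reagents that add atoms: none
Why: Dess–Martin oxidation of the benzylic alcohol to the aryl ketone under conditions that spare the silyl and benzyl ethers.

Step 7
Reactants: 9 (R)-1-[5-(benzyloxy)-2-methylphenyl]-4-(tert-butyldimethylsilyloxy)pentan-1-one
Product: 10 (1R,4R)-1-[5-(benzyloxy)-2-methylphenyl]-4-(tert-butyldimethylsilyloxy)pentan-1-ol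
Conditions: (S)-2-methyl-CBS-oxazaborolidine (20 mol %), BH3·SMe2, THF, −20 °C
Reagents that add atoms: none
Why: Corey–Bakshi–Shibata reduction of an aryl alkyl ketone, in which the aryl group acts as the large substituent so that the (S)-catalyst should deliver hydride to give the (1R)-carbinol.

Step 8
Reactants: 10 (1R,4R)-1-[5-(benzyloxy)-2-methylphenyl]-4-(tert-butyldimethylsilyloxy)pentan-1-ol
Product: 11 4-(benzyloxy)-1-methyl-2-[(1R,4R)-4-(tert-butyldimethylsilyloxy)-1-(triisopropylsilyloxy)pentyl]benzene
Conditions: TIPSOTf, 2,6-lutidine, CH2Cl2, 0 → 23 °C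
Reagents that add atoms: triisopropylsilyl trifluoromethanesulfonate, CC(C)[Si](C(C)C)(C(C)C)OS(=O)(=O)C(F)(F)F
Why: Silylation of the hindered benzylic alcohol with a silyl triflate gives a triisopropylsilyl ether that outlasts the later acid removal of the C4 tert-butyldimethylsilyl ether and the base of the ring closure.

Step 9
Reactants: 11 4-(benzyloxy)-1-methyl-2-[(1R,4R)-4-(tert-butyldimethylsilyloxy)-1-(triisopropylsilyloxy)pentyl]benzene
Product: 12 1-(benzyloxy)-2-iodo-4-methyl-5-[(1R,4R)-4-(tert-butyldimethylsilyloxy)-1-(triisopropylsilyloxy)pentyl]benzene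
Conditions: NIS, CF3CO2H (cat.), MeCN, 0 °C
Reagents that add atoms: N-iodosuccinimide, O=C1CCC(=O)N1I
Why: Electrophilic aromatic iodination goes to C7, which is ortho to the benzyloxy group and para to the C10 alkyl group, because the para position is occupied by the methyl group and C9 is shielded by the branched side chain.

Step 10
Reactants: 12 1-(benzyloxy)-2-iodo-4-methyl-5-[(1R,4R)-4-(tert-butyldimethylsilyloxy)-1-(triisopropylsilyloxy)pentyl]benzene; 13 benzyl 2-chloropropanoate (racemic)
Product: 14 benzyl (2S)-2-{2-(benzyloxy)-5-methyl-4-[(1R,4R)-4-(tert-butyldimethylsilyloxy)-1-(triisopropylsilyloxy)pentyl]phenyl}propanoate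
Conditions: NiBr2·diglyme (10 mol %), chiral 4,4'-dialkyl-2,2'-bioxazoline ligand (12 mol %, the enantiomer that gives 11S, to be assigned on a model ortho-benzyloxy aryl iodide), Mn powder, Me3SiCl (cat.), DMA, 10 °C
Reagents that add atoms: none
Why: Nickel-catalysed enantioconvergent reductive cross-coupling of an aryl iodide with a racemic α-chloro ester forms C7–C11, the α-ester radical being captured by the aryl-nickel species so that the chiral ligand, not the remote C1 and C4 centres, sets C11 as S.

Step 11
Reactants: 14 benzyl (2S)-2-{2-(benzyloxy)-5-methyl-4-[(1R,4R)-4-(tert-butyldimethylsilyloxy)-1-(triisopropylsilyloxy)pentyl]phenyl}propanoate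
Product: 15 benzyl (2S)-2-{2-(benzyloxy)-4-[(1R,4R)-4-hydroxy-1-(triisopropylsilyloxy)pentyl]-5-methylphenyl}propanoate
Conditions: AcOH–THF–H2O (3:1:1), 40 °C
Reagents that add atoms: none
Why: Selective acid hydrolysis of the less hindered and more labile secondary tert-butyldimethylsilyl ether in the presence of the benzylic triisopropylsilyl ether, run without an alcohol solvent so that the benzyl ester is not transesterified.

Step 12
Reactants: 15 benzyl (2S)-2-{2-(benzyloxy)-4-[(1R,4R)-4-hydroxy-1-(triisopropylsilyloxy)pentyl]-5-methylphenyl}propanoate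
Product: 16 benzyl (2S)-2-{2-(benzyloxy)-4-[(1R,4R)-4-(methanesulfonyloxy)-1-(triisopropylsilyloxy)pentyl]-5-methylphenyl}propanoate
Conditions: MsCl, Et3N, CH2Cl2, 0 °C
Reagents that add atoms: methanesulfonyl chloride, CS(Cl)(=O)=O
Why: Mesylation of the secondary alcohol with retention at C4, done while the phenol is still benzylated so that only the aliphatic hydroxyl is sulfonylated.

Step 13
Reactants: 16 benzyl (2S)-2-{2-(benzyloxy)-4-[(1R,4R)-4-(methanesulfonyloxy)-1-(triisopropylsilyloxy)pentyl]-5-methylphenyl}propanoate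
Product: 17 (2S)-2-{2-hydroxy-4-[(1R,4R)-4-(methanesulfonyloxy)-1-(triisopropylsilyloxy)pentyl]-5-methylphenyl}propanoic acid
Conditions: H2 (1 atm), 10% Pd/C, EtOAc, 23 °C
Reagents that add atoms: none
Why: Hydrogenolysis cleaves the aryl benzyl ether and the benzyl ester in one operation under neutral conditions that the alkyl mesylate and the silyl ether tolerate, no halogen being present at this stage.

Step 14
Reactants: 17 (2S)-2-{2-hydroxy-4-[(1R,4R)-4-(methanesulfonyloxy)-1-(triisopropylsilyloxy)pentyl]-5-methylphenyl}propanoic acid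
Product: 18 (2S)-2-{3-bromo-2-hydroxy-4-[(1R,4R)-4-(methanesulfonyloxy)-1-(triisopropylsilyloxy)pentyl]-5-methylphenyl}propanoic acid
Conditions: NBS (1.0 equiv), MeCN, −20 → 0 °C, dark; product used at once
Reagents that add atoms: N-bromosuccinimide, O=C1CCC(=O)N1Br
Why: Electrophilic bromination of the free phenol goes to C9, the only open ortho position (the para carbon and the other ortho carbon are substituted), under conditions too mild to lactonise the hydroxy acid.

Step 15
Reactants: 18 (2S)-2-{3-bromo-2-hydroxy-4-[(1R,4R)-4-(methanesulfonyloxy)-1-(triisopropylsilyloxy)pentyl]-5-methylphenyl}propanoic acid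
Product: 21 methyl 9-bromo-8-oxo-1β-(triisopropylsilyloxy)eremophila-6,9-dien-12-oate, via dipotassium phenolate carboxylate 19 (not isolated), via potassium dienone carboxylate 20 (not isolated)
Conditions: KOtBu (2.0 equiv), THF–DMF, 0.005 M, 0 → 50 °C; then MeI, 0 → 23 °C
Reagents that add atoms: iodomethane, CI
Why: Two equivalents of KOtBu give the phenolate carboxylate 19, whose para carbon C5 (largest HOMO coefficient of the phenolate) displaces the secondary mesylate at C4 in an intramolecular SN2 reaction, forming C4–C5 and turning ring B into the cross-conjugated dienone 20, which cannot rearomatise because C5 is quaternary; MeI then esterifies the carboxylate in the same flask. The closest known reaction type is the intramolecular para-alkylation of phenolates by tethered sulfonates or halides (aryl participation of the Ar2-6 kind) that gives fused cyclohexa-2,5-dienones, secondary electrophiles and substituted para carbons included. Ring A closes in the 6-exo-tet mode. C4 is set by inversion of the (4R)-mesylate to 4S, and C5 by a chair-like transition state in which H-1 lies in the arene plane next to the C9 bromine (least allylic 1,3-strain), the silyloxy group is axial on the face away from the incoming C4 and the C4 methyl is equatorial, so that the new bond forms on the α face and the C5 methyl ends β, cis to the C4 methyl and to O-1. The step needs para over ortho and carbon over oxygen alkylation: the C9 bromine blocks the ortho carbon that would otherwise lead to a tetralol, the meta tether makes intramolecular O-alkylation geometrically impossible, and high dilution suppresses the intermolecular one. It also needs C11 to keep its configuration, which the carboxylate secures, since it can neither be deprotonated at its α carbon nor acylate the neighbouring phenolate to a benzofuranone.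

Step 16
Reactants: 21 methyl 9-bromo-8-oxo-1β-(triisopropylsilyloxy)eremophila-6,9-dien-12-oate
Product: 22 methyl 8-oxo-1β-(triisopropylsilyloxy)eremophila-6,9-dien-12-oate
Conditions: Pd(OAc)2 (5 mol %), PPh3 (10 mol %), HCO2H, Et3N, DMF, 45 °C
Reagents that add atoms: none
Why: Palladium-catalysed formate hydrodehalogenation, in which zerovalent palladium inserts readily into the C9–Br bond of the α-bromo enone and formate supplies the hydride, under conditions too weakly basic to touch C11.

Step 17
Reactants: 22 methyl 8-oxo-1β-(triisopropylsilyloxy)eremophila-6,9-dien-12-oate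
Product: 23 methyl 1β-hydroxy-8-oxoeremophila-6,9-dien-12-oate
Conditions: HF·pyridine, pyridine, THF, 0 → 23 °C
Reagents that add atoms: none
Why: Fluoride desilylation under weakly acidic, non-basic conditions avoids base-induced isomerisation of the γ-hydroxy enone and epimerisation at C11.

Step 18
Reactants: 23 methyl 1β-hydroxy-8-oxoeremophila-6,9-dien-12-oate; 24 angelic acid
Product: 26 methyl 1β-angeloyloxy-8-oxoeremophila-6,9-dien-12-oate (CNP0166395.1), via angelic 2,4,6-trichlorobenzoic anhydride 25 (not isolated)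
Conditions: 24, 2,4,6-Cl3C6H2COCl, Et3N, toluene, 23 °C; then 23, toluene, 75 °C
Reagents that add atoms: none
Why: Yamaguchi esterification through the mixed anhydride, run without a nucleophilic amine catalyst, acylates the secondary allylic alcohol at the less hindered angeloyl carbonyl and should keep the Z double bond from isomerising to the tiglate.

**Compound list**

1 | (R)-butane-1,3-diol | C[C@@H](O)CCO | starting material
2 | (R)-3-hydroxybutyl 4-methylbenzenesulfonate | C[C@@H](O)CCOS(=O)(=O)c1ccc(C)cc1 | intermediate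
3 | (R)-3-(tert-butyldimethylsilyloxy)butyl 4-methylbenzenesulfonate | C[C@@H](O[Si](C)(C)C(C)(C)C)CCOS(=O)(=O)c1ccc(C)cc1 | intermediate
4 | (R)-(4-bromobutan-2-yl)oxy(tert-butyl)dimethylsilane | C[C@@H](O[Si](C)(C)C(C)(C)C)CCBr | intermediate
5 | 5-hydroxy-2-methylbenzaldehyde | Cc1ccc(O)cc1C=O | starting material
6 | 5-(benzyloxy)-2-methylbenzaldehyde | Cc1ccc(OCc2ccccc2)cc1C=O | intermediate
7 | (R)-[3-(tert-butyldimethylsilyloxy)butyl]magnesium bromide | C[C@@H](O[Si](C)(C)C(C)(C)C)CC[Mg]Br | intermediate
8 | (4R)-1-[5-(benzyloxy)-2-methylphenyl]-4-(tert-butyldimethylsilyloxy)pentan-1-ol, both C1 epimers | Cc1ccc(OCc2ccccc2)cc1C(O)CC[C@@H](C)O[Si](C)(C)C(C)(C)C | intermediate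
9 | (R)-1-[5-(benzyloxy)-2-methylphenyl]-4-(tert-butyldimethylsilyloxy)pentan-1-one | Cc1ccc(OCc2ccccc2)cc1C(=O)CC[C@@H](C)O[Si](C)(C)C(C)(C)C | intermediate
10 | (1R,4R)-1-[5-(benzyloxy)-2-methylphenyl]-4-(tert-butyldimethylsilyloxy)pentan-1-ol | Cc1ccc(OCc2ccccc2)cc1[C@H](O)CC[C@@H](C)O[Si](C)(C)C(C)(C)C | intermediate
11 | 4-(benzyloxy)-1-methyl-2-[(1R,4R)-4-(tert-butyldimethylsilyloxy)-1-(triisopropylsilyloxy)pentyl]benzene | Cc1ccc(OCc2ccccc2)cc1[C@H](O[Si](C(C)C)(C(C)C)C(C)C)CC[C@@H](C)O[Si](C)(C)C(C)(C)C | intermediate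
12 | 1-(benzyloxy)-2-iodo-4-methyl-5-[(1R,4R)-4-(tert-butyldimethylsilyloxy)-1-(triisopropylsilyloxy)pentyl]benzene | Cc1cc(I)c(OCc2ccccc2)cc1[C@H](O[Si](C(C)C)(C(C)C)C(C)C)CC[C@@H](C)O[Si](C)(C)C(C)(C)C | intermediate
13 | benzyl 2-chloropropanoate (racemic) | CC(Cl)C(=O)OCc1ccccc1 | starting material
14 | benzyl (2S)-2-{2-(benzyloxy)-5-methyl-4-[(1R,4R)-4-(tert-butyldimethylsilyloxy)-1-(triisopropylsilyloxy)pentyl]phenyl}propanoate | Cc1cc([C@H](C)C(=O)OCc2ccccc2)c(OCc2ccccc2)cc1[C@H](O[Si](C(C)C)(C(C)C)C(C)C)CC[C@@H](C)O[Si](C)(C)C(C)(C)C | intermediate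
15 | benzyl (2S)-2-{2-(benzyloxy)-4-[(1R,4R)-4-hydroxy-1-(triisopropylsilyloxy)pentyl]-5-methylphenyl}propanoate | Cc1cc([C@H](C)C(=O)OCc2ccccc2)c(OCc2ccccc2)cc1[C@H](O[Si](C(C)C)(C(C)C)C(C)C)CC[C@@H](C)O | intermediate
16 | benzyl (2S)-2-{2-(benzyloxy)-4-[(1R,4R)-4-(methanesulfonyloxy)-1-(triisopropylsilyloxy)pentyl]-5-methylphenyl}propanoate | Cc1cc([C@H](C)C(=O)OCc2ccccc2)c(OCc2ccccc2)cc1[C@H](O[Si](C(C)C)(C(C)C)C(C)C)CC[C@@H](C)OS(C)(=O)=O | intermediate
17 | (2S)-2-{2-hydroxy-4-[(1R,4R)-4-(methanesulfonyloxy)-1-(triisopropylsilyloxy)pentyl]-5-methylphenyl}propanoic acid | Cc1cc([C@H](C)C(=O)O)c(O)cc1[C@H](O[Si](C(C)C)(C(C)C)C(C)C)CC[C@@H](C)OS(C)(=O)=O | intermediate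
18 | (2S)-2-{3-bromo-2-hydroxy-4-[(1R,4R)-4-(methanesulfonyloxy)-1-(triisopropylsilyloxy)pentyl]-5-methylphenyl}propanoic acid | Cc1cc([C@H](C)C(=O)O)c(O)c(Br)c1[C@H](O[Si](C(C)C)(C(C)C)C(C)C)CC[C@@H](C)OS(C)(=O)=O | intermediate
19 | dipotassium phenolate carboxylate of 18 | Cc1cc([C@H](C)C(=O)[O-])c([O-])c(Br)c1[C@H](O[Si](C(C)C)(C(C)C)C(C)C)CC[C@@H](C)OS(C)(=O)=O.[K+].[K+] | intermediate
20 | potassium 9-bromo-8-oxo-1β-(triisopropylsilyloxy)eremophila-6,9-dien-12-oate | CC(C)[Si](C(C)C)(C(C)C)O[C@@H]1CC[C@H](C)[C@@]2(C)C=C([C@H](C)C(=O)[O-])C(=O)C(Br)=C12.[K+] | intermediate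
21 | methyl 9-bromo-8-oxo-1β-(triisopropylsilyloxy)eremophila-6,9-dien-12-oate (1R,4S,5S,11S) | CC(C)[Si](C(C)C)(C(C)C)O[C@@H]1CC[C@H](C)[C@@]2(C)C=C([C@H](C)C(=O)OC)C(=O)C(Br)=C12 | intermediate
22 | methyl 8-oxo-1β-(triisopropylsilyloxy)eremophila-6,9-dien-12-oate | CC(C)[Si](C(C)C)(C(C)C)O[C@@H]1CC[C@H](C)[C@@]2(C)C=C([C@H](C)C(=O)OC)C(=O)C=C12 | intermediate
23 | methyl 1β-hydroxy-8-oxoeremophila-6,9-dien-12-oate | O[C@@H]1CC[C@H](C)[C@@]2(C)C=C([C@H](C)C(=O)OC)C(=O)C=C12 | intermediate
24 | angelic acid, (Z)-2-methylbut-2-enoic acid | C/C=C(/C)C(=O)O | starting material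
25 | angelic 2,4,6-trichlorobenzoic anhydride | C/C=C(/C)C(=O)OC(=O)c1c(Cl)cc(Cl)cc1Cl | intermediate
26 | methyl 1β-angeloyloxy-8-oxoeremophila-6,9-dien-12-oate (CNP0166395.1) | C/C=C(/C)C(=O)O[C@@H]1CC[C@H](C)[C@@]2(C)C=C([C@H](C)C(=O)OC)C(=O)C=C12 | target

**Count and risks**

Total: 18 steps. Longest linear sequence: 17 steps (from diol 1 through steps 1–3 and 5–18 to 26).

Steps most likely to fail:

1. Step 15 (ring closure). What may go wrong: elimination of the secondary mesylate, or simple lack of reactivity at the methyl-bearing para carbon, may outrun C–C bond formation; attack on the wrong face of C5 is the second concern.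
Fallback: the C4 hydroxyl is activated by redox condensation in the presence of the free phenol (Mitsunobu-type alkylative dearomatisation, a reaction type known from phenol spirocyclisations), with no preformed sulfonate and no metal phenolate. It sets out from alcohol 15. Hydrogenolysis (H2, Pd/C, EtOAc) should give (2S)-2-{2-hydroxy-4-[(1R,4R)-4-hydroxy-1-(triisopropylsilyloxy)pentyl]-5-methylphenyl}propanoic acid F1. Me3SiCHN2 in toluene–MeOH should give its methyl ester F2. NBS in MeCN should brominate C9 to give the bromophenol methyl ester F3. PPh3 and diisopropyl azodicarboxylate in dilute toluene should then close ring A with inversion at C4, and the route is rejoined at 21.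

2. Step 10 (nickel coupling). What may go wrong: the ortho-benzyloxy aryl iodide may react sluggishly, so that hydrodeiodination or homocoupling competes, or the ligand may control C11 insufficiently.
Fallback: C7–C11 is made without a stereocentre and C11 is set by asymmetric hydrogenation. It sets out from iodide 12. Stille coupling with methyl 2-(tributylstannyl)acrylate (Pd(PPh3)4, CuI, CsF, DMF) should give the methyl 2-arylacrylate F4. LiOH in THF–H2O should give the 2-arylacrylic acid F5. Hydrogenation with Ru(OAc)2[(S)-BINAP] (H2, 100 atm, MeOH), which leaves the benzyl ether alone, should give the (2S)-2-arylpropanoic acid F6. BnBr and K2CO3 in DMF convert it into benzyl ester 14, where the route is rejoined.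

3. Step 18 (angeloylation). What may go wrong: the angeloyl group may isomerise to tigloyl during activation, or the axial 1β-hydroxyl, which is flanked by the C5 methyl and C9, may acylate too slowly.
Fallback: the Z double bond is built on the ester by a Still–Gennari olefination. It sets out from alcohol 23. Acylation with 2-[bis(2,2,2-trifluoroethoxy)phosphoryl]propanoic acid (N-ethyl-N'-(3-dimethylaminopropyl)carbodiimide, DMAP cat., CH2Cl2) should give the phosphonopropanoate ester F7. Treatment with KN(SiMe3)2 (1.0 equiv) and 18-crown-6 in THF at −78 °C followed by acetaldehyde should give the Z-configured 2-methylbut-2-enoate, that is target 26.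

**Further compounds**

F1 | step 15 | (2S)-2-{2-hydroxy-4-[(1R,4R)-4-hydroxy-1-(triisopropylsilyloxy)pentyl]-5-methylphenyl}propanoic acid | Cc1cc([C@H](C)C(=O)O)c(O)cc1[C@H](O[Si](C(C)C)(C(C)C)C(C)C)CC[C@@H](C)O
F2 | step 15 | methyl (2S)-2-{2-hydroxy-4-[(1R,4R)-4-hydroxy-1-(triisopropylsilyloxy)pentyl]-5-methylphenyl}propanoate | Cc1cc([C@H](C)C(=O)OC)c(O)cc1[C@H](O[Si](C(C)C)(C(C)C)C(C)C)CC[C@@H](C)O
F3 | step 15 | methyl (2S)-2-{3-bromo-2-hydroxy-4-[(1R,4R)-4-hydroxy-1-(triisopropylsilyloxy)pentyl]-5-methylphenyl}propanoate | Cc1cc([C@H](C)C(=O)OC)c(O)c(Br)c1[C@H](O[Si](C(C)C)(C(C)C)C(C)C)CC[C@@H](C)O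
F4 | step 10 | methyl 2-{2-(benzyloxy)-5-methyl-4-[(1R,4R)-4-(tert-butyldimethylsilyloxy)-1-(triisopropylsilyloxy)pentyl]phenyl}acrylate | Cc1cc(C(=C)C(=O)OC)c(OCc2ccccc2)cc1[C@H](O[Si](C(C)C)(C(C)C)C(C)C)CC[C@@H](C)O[Si](C)(C)C(C)(C)C
F5 | step 10 | 2-{2-(benzyloxy)-5-methyl-4-[(1R,4R)-4-(tert-butyldimethylsilyloxy)-1-(triisopropylsilyloxy)pentyl]phenyl}acrylic acid | Cc1cc(C(=C)C(=O)O)c(OCc2ccccc2)cc1[C@H](O[Si](C(C)C)(C(C)C)C(C)C)CC[C@@H](C)O[Si](C)(C)C(C)(C)C
F6 | step 10 | (2S)-2-{2-(benzyloxy)-5-methyl-4-[(1R,4R)-4-(tert-butyldimethylsilyloxy)-1-(triisopropylsilyloxy)pentyl]phenyl}propanoic acid | Cc1cc([C@H](C)C(=O)O)c(OCc2ccccc2)cc1[C@H](O[Si](C(C)C)(C(C)C)C(C)C)CC[C@@H](C)O[Si](C)(C)C(C)(C)C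
F7 | step 18 | methyl 1β-{2-[bis(2,2,2-trifluoroethoxy)phosphoryl]propanoyloxy}-8-oxoeremophila-6,9-dien-12-oate | CC(C(=O)O[C@@H]1CC[C@H](C)[C@@]2(C)C=C([C@H](C)C(=O)OC)C(=O)C=C12)P(=O)(OCC(F)(F)F)OCC(F)(F)F
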